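The runs are calculated with made-up constants; scatter was added.

If you repeat this flask, watch the solid as well as the solution, since a slowing rise of c(dissolved substrate) can mean two different things.

the same everywhere: partner 1.43 M
- east: solid substrate 1.3 M; the very flask that is asked about, followed so far
- south-west: solid substrate 2 M; run made earlier
- flask: solid substrate 1.3 M; time 2.0 h

| run | time / min | target / % | dissolved substrate / % |
|---|---|---|---|
| east | 4.00 | 0.4 | 2.8 |
| east | 8.00 | 0.5 | 4.3 |
| east | 20.0 | 2.7 | 6.5 |
| east | 50.0 | 6.3 | 12.8 |
| south-west | 6.00 | 0.3 | 1.0 |
| south-west | 15.0 | 1.1 | 3.9 |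
| south-west | 40.0 | 3.5 | 6.9 |
| south-west | 80.0 | 5.0 | 9.4 |

(each reading ± 0.5 percentage points)

- as a solid, counted per litre of solution: solid substrate
- the numbers in the tables scatter by 0.5 percentage points (one standard deviation)
- at the start none of the solid substrate is in solution
- dissolved substrate means what is dissolved; the solid is not counted in it

1. amount of target at 2.0 h, in percent of the solid substrate charged
2. concentration of dissolved substrate in solution at 2.0 h, in percent of saturation

First, does the charge of solid change how fast it enters solution? At 8.00 min the east run gives 0.00780 M min⁻¹: this is the feed, the molarity leaving the solid per minute, read as dissolved substrate plus target. The south-west run, with 1.54 times the solid, reads 0.00667 M min⁻¹ at 15.0 min, less than a proportional feed. So I take the feed as zero-order in solid.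

How long does the solid last? At that feed I reckon the east charge to last 2.78 h, longer than the asked time, so I expect 28.0% of it left at 2.0 h.

Then is saturation near? Held to 50.0 min, the east feed gives 0.390 M, yet dissolved substrate plus target read 0.248 M. If the feed held, 0.142 M has gone somewhere unread. I therefore read the slowing rise as loss from solution, not as saturation, and expect the flask well below saturation.

The forecast differs on saturation: “saturation is about 0.2 M”. It gives 9.6% (7.5% to 14%) and 97% (88% to 100%).

The flask gives 10.3% and 32.6%.

    dissolved substrate + partner → target (k = 0.0400 M⁻¹ min⁻¹)
    2 dissolved substrate → side product (k = 0.0430 M⁻¹ min⁻¹)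
    target ⇌ isomer of the product (K = 1.80, k = 0.0760 min⁻¹)
    2 partner → homo dimer (k = 0.00880 M⁻¹ min⁻¹)
    solid substrate ⇌ dissolved substrate, rate k5*(cs5 - [dissolved substrate]) while solid is left; crystals form when [dissolved substrate] > cs5 (solubility = 0.660 M, k = 0.0140 min⁻¹)

At 2.0 h the asked flask holds 35.1% solid substrate, against my reckoned 28.0%. Read the same flask at 50 min: the feed leaves 70.0% of the solid, and it holds 70.3%. The unread gap, 10.9% of the charge, stands beside 6.73% isomer of the product plus 4.45% side product, together 11.2%.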